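The route rests on disconnecting the C3–ring B bond and the C2–H bond at once. C2, the lone stereocentre, is a methine flanked by ring A and the ester carbonyl, and its neighbour C3 is a methylene attached to ring B, so the skeleton can be assembled from an achiral atropate by delivering ring B to the terminal CH2 and a hydrogen to the ring A-bearing carbon. A rhodium/BINAP conjugate arylation with catalyst-controlled protonation does both in one operation and leaves the three C–Br bonds alone. The partners are a MOM-protected methyl 2-(ring A)acrylate and a MOM-protected 2,3-dibromoaryl pinacol boronate, both made from 5-bromovanillin; acidic methanolysis then frees the phenols.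

Key step: step 14

Remark: the target is the 2R ester (CO2Me > ring A > CH2 > H); ring A is 3-bromo-5-hydroxy-4-methoxyphenyl on C2 and ring B is 2,3-dibromo-4,5-dihydroxyphenyl on C3.

Remark: 5-bromovanillin carries its methyl on the oxygen remote from bromine, whereas ring A needs it on the oxygen next to bromine; direct MOM protection would give the regioisomeric 3-bromo-5-methoxy-4-(methoxymethoxy) ring, so the methyl is removed and put back on O-4 (steps 1 and 2).

Remark: the rhodium catalyst is used as the preformed, cyclooctadiene-free hydroxo BINAP dimer, because diene-bound rhodium would run a fast racemic background reaction.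

Assumption: the enantiomer of BINAP is chosen to give the 2R ester; the sense of induction for an atropate cannot be predicted securely, and a first run settles the choice.

Step 1
Reactants: 1 5-bromovanillin (3-bromo-4-hydroxy-5-methoxybenzaldehyde)
Product: 2 3-bromo-4,5-dihydroxybenzaldehyde
Conditions: AlCl3, pyridine, CH2Cl2, reflux; aq. HCl work-up
Reagents that add atoms: none
Why: Lewis-acid cleavage of a guaiacol ether, in which AlCl3 chelates the o-hydroxyanisole unit and pyridine removes the activated O-methyl group by SN2 attack, a process specific for a methoxy group next to a free phenol that leaves the aldehyde and the C–Br bond alone.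

Step 2
Reactants: 2 3-bromo-4,5-dihydroxybenzaldehyde
Product: 3 3-bromo-5-hydroxy-4-methoxybenzaldehyde
Conditions: MeI (1.05 equiv), Li2CO3, DMF, 45 °C
Reagents that add atoms: iodomethane, CI
Why: Regioselective Williamson etherification, since the 4-OH is para to the formyl group and ortho to bromine and is the more acidic phenol, so a weak base and one equivalent of MeI should alkylate the 4-phenoxide and place the methyl on the oxygen next to bromine.

Step 3
Reactants: 3 3-bromo-5-hydroxy-4-methoxybenzaldehyde
Product: 4 3-bromo-4-methoxy-5-(methoxymethoxy)benzaldehyde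
Conditions: MOMCl, i-Pr2NEt, CH2Cl2, 0 °C → rt
Reagents that add atoms: chloromethyl methyl ether, COCCl
Why: O-alkylation of the remaining phenol with an α-chloro ether (acetal protection) gives a MOM ether that withstands the basic, reducing and rhodium-catalysed steps ahead and is removed by the final acidic methanolysis.

Step 4
Reactants: 4 3-bromo-4-methoxy-5-(methoxymethoxy)benzaldehyde
Product: 5 (±)-1-[3-bromo-4-methoxy-5-(methoxymethoxy)phenyl]-2,2,2-trichloroethan-1-ol
Conditions: CHCl3, DBU (1 equiv), 0 °C → rt
Reagents that add atoms: chloroform, ClC(Cl)Cl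
Why: Base-mediated 1,2-addition of trichloromethanide to a non-enolisable aryl aldehyde gives the trichloromethyl carbinol as a racemate, whose stereocentre is irrelevant because it becomes a CH2 group in step 5.

Step 5
Reactants: 5 (±)-1-[3-bromo-4-methoxy-5-(methoxymethoxy)phenyl]-2,2,2-trichloroethan-1-ol
Product: 8 [3-bromo-4-methoxy-5-(methoxymethoxy)phenyl]acetic acid, via dichloroepoxide 6 (not isolated), via acyl chloride 7 (not isolated)
Conditions: NaBH4, NaOH, t-BuOH, 55 °C; then cold aq. citric acid to pH 4
Reagents that add atoms: sodium hydroxide, [Na+].[OH-]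
Why: Reductive Jocic–Reeve homologation, in which hydroxide closes the carbinol to the gem-dichloroepoxide, borohydride opens it at the benzylic carbon to the acyl chloride and hydroxide converts that to the carboxylate, all under basic conditions that the MOM ether and the aryl bromide tolerate.

Step 6
Reactants: 8 [3-bromo-4-methoxy-5-(methoxymethoxy)phenyl]acetic acid
Product: 9 methyl [3-bromo-4-methoxy-5-(methoxymethoxy)phenyl]acetate
Conditions: MeI, K2CO3, DMF, rt
Reagents that add atoms: iodomethane, CI
Why: SN2 O-methylation of the carboxylate forms the ester without the acid of a Fischer esterification, which the MOM ether would not survive.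

Step 7
Reactants: 9 methyl [3-bromo-4-methoxy-5-(methoxymethoxy)phenyl]acetate
Product: 11 methyl 2-[3-bromo-4-methoxy-5-(methoxymethoxy)phenyl]prop-2-enoate, via hydroxymethyl ester 10 (not isolated)
Conditions: (CH2O)n, K2CO3, Bu4NI (cat.), toluene, 80 °C
Reagents that add atoms: formaldehyde (from paraformaldehyde), C=O
Why: α-Methylenation of an arylacetic ester, in which the benzylic enolate undergoes aldol addition to formaldehyde and the β-hydroxy ester loses water by E1cB elimination, so the racemic centre of 10 disappears in the alkene.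

Step 8
Reactants: 1 5-bromovanillin (3-bromo-4-hydroxy-5-methoxybenzaldehyde)
Product: 12 2,3-dibromo-4-hydroxy-5-methoxybenzaldehyde
Conditions: Br2, Fe powder (cat.), AcOH, rt
Reagents that add atoms: bromine, BrBr
Why: Electrophilic aromatic bromination with FeBr3 formed in the flask should enter para to the methoxy group, the other free site between formyl and methoxy being only ortho-activated, which gives the vicinal dibromo pattern of ring B.

Step 9
Reactants: 12 2,3-dibromo-4-hydroxy-5-methoxybenzaldehyde
Product: 13 2,3-dibromo-4,5-dihydroxybenzaldehyde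
Conditions: AlCl3, pyridine, CH2Cl2, reflux; aq. HCl work-up
Reagents that add atoms: none
Why: The same chelation-assisted guaiacol ether cleavage as in step 1 removes the methyl group next to the free phenol and leaves the aldehyde and both C–Br bonds intact.

Step 10
Reactants: 13 2,3-dibromo-4,5-dihydroxybenzaldehyde
Product: 14 2,3-dibromo-4,5-bis(methoxymethoxy)benzaldehyde
Conditions: MOMCl (3 equiv), i-Pr2NEt, CH2Cl2, 0 °C → rt
Reagents that add atoms: chloromethyl methyl ether, COCCl
Why: Double O-alkylation of the catechol (acetal protection) puts the same protecting group on all phenols of both rings, so a single acidic step removes them at the end.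

Step 11
Reactants: 14 2,3-dibromo-4,5-bis(methoxymethoxy)benzaldehyde
Product: 15 2,3-dibromo-4,5-bis(methoxymethoxy)benzoic acid
Conditions: NaClO2, NaH2PO4, 2-methyl-2-butene, t-BuOH/H2O, rt
Reagents that add atoms: sodium chlorite, [Na+].[O-]Cl=O
Why: Pinnick oxidation (addition of chlorous acid to the aldehyde and fragmentation to the acid) in phosphate buffer with an alkene scavenger for HOCl is mild enough for the MOM acetals and the electron-rich ring.

Step 12
Reactants: 15 2,3-dibromo-4,5-bis(methoxymethoxy)benzoic acid
Product: 18 2,3-dibromo-4,5-bis(methoxymethoxy)aniline, via acyl azide 16 (not isolated), via isocyanate 17 (not isolated)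
Conditions: (PhO)2P(O)N3, Et3N, toluene, rt → 90 °C; then 2 M aq. NaOH, THF, rt
Reagents that add atoms: diphenylphosphoryl azide, [N-]=[N+]=NP(=O)(Oc1ccccc1)Oc1ccccc1
Why: Curtius rearrangement, in which the acyl azide loses N2 with 1,2-shift of the aryl group to nitrogen and alkaline hydrolysis of the isocyanate with loss of CO2 gives the aniline without any acid that would threaten the MOM ethers.

Step 13
Reactants: 18 2,3-dibromo-4,5-bis(methoxymethoxy)aniline
Product: 20 2-[2,3-dibromo-4,5-bis(methoxymethoxy)phenyl]-4,4,5,5-tetramethyl-1,3,2-dioxaborolane, via diazonium tert-butoxide 19 (not isolated)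
Conditions: t-BuONO (1.5 equiv), B2pin2 (1.2 equiv), (PhCO2)2 (cat.), MeCN, rt
Reagents that add atoms: bis(pinacolato)diboron, CC1(C)OB(OC1(C)C)B1OC(C)(C)C(C)(C)O1
Why: Metal-free Sandmeyer-type borylation, in which non-acidic diazotisation gives the diazonium tert-butoxide, the alkoxide activates B2pin2 and loss of N2 gives an aryl radical that is borylated at the former C–N carbon, so with no transition metal and no acid present the two C–Br bonds and the MOM ethers stay.

Step 14
Reactants: 11 methyl 2-[3-bromo-4-methoxy-5-(methoxymethoxy)phenyl]prop-2-enoate; 20 2-[2,3-dibromo-4,5-bis(methoxymethoxy)phenyl]-4,4,5,5-tetramethyl-1,3,2-dioxaborolane (2 equiv)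
Product: 21 methyl (2R)-2-[3-bromo-4-methoxy-5-(methoxymethoxy)phenyl]-3-[2,3-dibromo-4,5-bis(methoxymethoxy)phenyl]propanoate
Conditions: [Rh(OH)(BINAP)]2 (3 mol %, antipode giving 2R), B(OH)3 (2 equiv), 1,4-dioxane/H2O (10:1), 50 °C
Reagents that add atoms: none
Why: [Rh(OH)(BINAP)]2 transmetalates with the boronate (water assisting) to an aryl–rhodium species of monovalent rhodium, which inserts the acrylate with ring B going to the unsubstituted CH2 terminus, and the resulting oxa-π-allyl rhodium enolate is protonated at C2 inside the chiral pocket of the bisphosphine, returning Rh–OH. The closest known reaction type is the rhodium-catalysed conjugate arylation of α-substituted acrylates with enantioselective protonation (a Hayashi–Miyaura addition ending in catalyst-controlled protonation). No ring is closed. The only new stereocentre, C2, is set under catalyst control by the BINAP ligand at the protonation, the acrylate being achiral. Regioselectivity is secured by the polarisation of the alkene by the ester and ring A, and chemoselectivity by the inertness of monovalent rhodium towards the three aryl C–Br bonds. Protonation of the rhodium-bound enolate must outrun β-hydride elimination, protonation of free enolate and later epimerisation of the acidic C2–H, which the diene-free catalyst, the weakly acidic B(OH)3 and the near-neutral medium at moderate temperature are chosen to ensure.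

Step 15
Reactants: 21 methyl (2R)-2-[3-bromo-4-methoxy-5-(methoxymethoxy)phenyl]-3-[2,3-dibromo-4,5-bis(methoxymethoxy)phenyl]propanoate
Product: 22 methyl (2R)-2-(3-bromo-5-hydroxy-4-methoxyphenyl)-3-(2,3-dibromo-4,5-dihydroxyphenyl)propanoate
Conditions: 1.25 M HCl in MeOH, degassed, rt → 40 °C
Reagents that add atoms: none
Why: Acid-catalysed transacetalisation (MOM ether methanolysis) releases the three phenols, while the methyl ester is degenerate towards methanol, the aryl methyl ether is stable and the C2–H is not enolised under these conditions, so the 2R configuration is kept.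

Compound list
1 | 5-bromovanillin (3-bromo-4-hydroxy-5-methoxybenzaldehyde) | COc1cc(C=O)cc(Br)c1O | starting material
2 | 3-bromo-4,5-dihydroxybenzaldehyde | O=Cc1cc(O)c(O)c(Br)c1 | intermediate
3 | 3-bromo-5-hydroxy-4-methoxybenzaldehyde | COc1c(O)cc(C=O)cc1Br | intermediate
4 | 3-bromo-4-methoxy-5-(methoxymethoxy)benzaldehyde | COCOc1cc(C=O)cc(Br)c1OC | intermediate
5 | (±)-1-[3-bromo-4-methoxy-5-(methoxymethoxy)phenyl]-2,2,2-trichloroethan-1-ol | COCOc1cc(C(O)C(Cl)(Cl)Cl)cc(Br)c1OC | intermediate
6 | (±)-3-[3-bromo-4-methoxy-5-(methoxymethoxy)phenyl]-2,2-dichlorooxirane (not isolated) | COCOc1cc(C2OC2(Cl)Cl)cc(Br)c1OC | intermediate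
7 | [3-bromo-4-methoxy-5-(methoxymethoxy)phenyl]acetyl chloride (not isolated) | COCOc1cc(CC(=O)Cl)cc(Br)c1OC | intermediate
8 | [3-bromo-4-methoxy-5-(methoxymethoxy)phenyl]acetic acid | COCOc1cc(CC(=O)O)cc(Br)c1OC | intermediate
9 | methyl [3-bromo-4-methoxy-5-(methoxymethoxy)phenyl]acetate | COCOc1cc(CC(=O)OC)cc(Br)c1OC | intermediate
10 | methyl (±)-2-[3-bromo-4-methoxy-5-(methoxymethoxy)phenyl]-3-hydroxypropanoate (not isolated) | COCOc1cc(C(CO)C(=O)OC)cc(Br)c1OC | intermediate
11 | methyl 2-[3-bromo-4-methoxy-5-(methoxymethoxy)phenyl]prop-2-enoate | C=C(C(=O)OC)c1cc(OCOC)c(OC)c(Br)c1 | intermediate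
12 | 2,3-dibromo-4-hydroxy-5-methoxybenzaldehyde | COc1cc(C=O)c(Br)c(Br)c1O | intermediate
13 | 2,3-dibromo-4,5-dihydroxybenzaldehyde | O=Cc1cc(O)c(O)c(Br)c1Br | intermediate
14 | 2,3-dibromo-4,5-bis(methoxymethoxy)benzaldehyde | COCOc1cc(C=O)c(Br)c(Br)c1OCOC | intermediate
15 | 2,3-dibromo-4,5-bis(methoxymethoxy)benzoic acid | COCOc1cc(C(=O)O)c(Br)c(Br)c1OCOC | intermediate
16 | 2,3-dibromo-4,5-bis(methoxymethoxy)benzoyl azide (not isolated) | COCOc1cc(C(=O)N=[N+]=[N-])c(Br)c(Br)c1OCOC | intermediate
17 | 2,3-dibromo-1-isocyanato-4,5-bis(methoxymethoxy)benzene (not isolated) | COCOc1cc(N=C=O)c(Br)c(Br)c1OCOC | intermediate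
18 | 2,3-dibromo-4,5-bis(methoxymethoxy)aniline | COCOc1cc(N)c(Br)c(Br)c1OCOC | intermediate
19 | 2,3-dibromo-4,5-bis(methoxymethoxy)benzenediazonium tert-butoxide (not isolated) | COCOc1cc([N+]#N)c(Br)c(Br)c1OCOC.CC(C)(C)[O-] | intermediate
20 | 2-[2,3-dibromo-4,5-bis(methoxymethoxy)phenyl]-4,4,5,5-tetramethyl-1,3,2-dioxaborolane | CC1(C)OB(OC1(C)C)c1cc(OCOC)c(OCOC)c(Br)c1Br | intermediate
21 | methyl (2R)-2-[3-bromo-4-methoxy-5-(methoxymethoxy)phenyl]-3-[2,3-dibromo-4,5-bis(methoxymethoxy)phenyl]propanoate | COC(=O)[C@H](Cc1cc(OCOC)c(OCOC)c(Br)c1Br)c1cc(OCOC)c(OC)c(Br)c1 | intermediate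
22 | methyl (2R)-2-(3-bromo-5-hydroxy-4-methoxyphenyl)-3-(2,3-dibromo-4,5-dihydroxyphenyl)propanoate | COC(=O)[C@H](Cc1cc(O)c(O)c(Br)c1Br)c1cc(O)c(OC)c(Br)c1 | target

Total step count: 15 (ring A branch 7, ring B branch 6, coupling and deprotection 2).
Longest linear sequence: 9 steps (steps 1–7, 14 and 15).

Steps most likely to fail

Step 14. The hindered ortho-bromo boronate may transmetalate slowly, so that hydrolytic loss of boron wins. The rhodium enolate may undergo β-hydride elimination instead of protonation. Protonation may occur with poor facial discrimination or on free enolate, and the acidic C2–H may epimerise afterwards. The fallback is an auxiliary-controlled benzylation that sets out from acid 8 and aldehyde 14 and comes back at 21. Acid 8 is activated with pivaloyl chloride and Et3N (THF, −20 °C) as the mixed pivalic anhydride F1, which acylates (R)-4-benzyl-1,3-oxazolidin-2-one in the presence of LiCl to give the N-arylacetyl oxazolidinone F2. In parallel 14 is reduced with NaBH4 (MeOH, 0 °C) to the benzyl alcohol F3 and converted with CBr4/PPh3 (CH2Cl2, 0 °C) into the benzyl bromide F4. Deprotonation of F2 with NaN(SiMe3)2 (THF, −78 °C) gives the chelated sodium Z-enolate F5, which F4 should alkylate on the face away from the benzyl group of the auxiliary (Evans alkylation) to give the 2R-configured alkylated imide F6. The R auxiliary is chosen because ring A outranks the new CH2 group, which reverses the descriptor relative to the familiar propionimide case. LiOH/H2O2 (THF/H2O, 0 °C) removes the auxiliary to give the (2R)-acid F7, and Me3SiCHN2 (toluene/MeOH, 0 °C) esterifies it to 21 without base.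

Step 13. Boryl transfer to the hindered, electron-rich aryl radical may be slow, so that hydrodediazoniation or azo and triazene coupling of the aniline with its own diazonium ion takes over. The fallback sets out from aniline 18 and comes back at 20. Aniline 18 is diazotised as in step 13 (t-BuONO, MeCN; diazonium salt 19) but in the presence of I2, which traps the aryl radical as the aryl iodide 2,3-dibromo-1-iodo-4,5-bis(methoxymethoxy)benzene F8 (aprotic Sandmeyer iodination). Iodine–magnesium exchange with i-PrMgCl·LiCl (THF, −40 °C) is much faster at C–I than at C–Br and gives the ortho-bromoaryl magnesium chloride F9, which is stable at this temperature. Quenching with 2-isopropoxy-4,4,5,5-tetramethyl-1,3,2-dioxaborolane gives 20.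

Step 5. Hydroxide or tert-butoxide may open the dichloroepoxide at the benzylic carbon in place of hydride, or the carbinol may revert to the aldehyde, which is then simply reduced. The fallback sets out from aldehyde 4 and comes back at ester 9, bypassing steps 4–6. Knoevenagel-type condensation of 4 with methyl (methylsulfanyl)methyl sulfoxide (BnMe3N+ OH−, THF, reflux) gives the ketene dithioacetal S-oxide F10. HCl in MeOH converts it into methyl (3-bromo-5-hydroxy-4-methoxyphenyl)acetate F11 (Ogura–Tsuchihashi arylacetic ester synthesis), with loss of the MOM group in the same acid. MOMCl/i-Pr2NEt (CH2Cl2) then restores the MOM ether and gives 9.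

Further compounds
F1 | step 14 | [3-bromo-4-methoxy-5-(methoxymethoxy)phenyl]acetic pivalic anhydride | COCOc1cc(CC(=O)OC(=O)C(C)(C)C)cc(Br)c1OC
F2 | step 14 | (4R)-4-benzyl-3-{[3-bromo-4-methoxy-5-(methoxymethoxy)phenyl]acetyl}-1,3-oxazolidin-2-one | COCOc1cc(CC(=O)N2[C@H](Cc3ccccc3)COC2=O)cc(Br)c1OC
F3 | step 14 | [2,3-dibromo-4,5-bis(methoxymethoxy)phenyl]methanol | COCOc1cc(CO)c(Br)c(Br)c1OCOC
F4 | step 14 | 2,3-dibromo-1-(bromomethyl)-4,5-bis(methoxymethoxy)benzene | COCOc1cc(CBr)c(Br)c(Br)c1OCOC
F5 | step 14 | sodium (Z)-enolate of F2 | [Na+].[O-]/C(=C\c1cc(OCOC)c(OC)c(Br)c1)N1[C@H](Cc2ccccc2)COC1=O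
F6 | step 14 | (4R)-4-benzyl-3-{(2R)-2-[3-bromo-4-methoxy-5-(methoxymethoxy)phenyl]-3-[2,3-dibromo-4,5-bis(methoxymethoxy)phenyl]propanoyl}-1,3-oxazolidin-2-one | O=C([C@H](Cc1cc(OCOC)c(OCOC)c(Br)c1Br)c1cc(OCOC)c(OC)c(Br)c1)N1[C@H](Cc2ccccc2)COC1=O
F7 | step 14 | (2R)-2-[3-bromo-4-methoxy-5-(methoxymethoxy)phenyl]-3-[2,3-dibromo-4,5-bis(methoxymethoxy)phenyl]propanoic acid | OC(=O)[C@H](Cc1cc(OCOC)c(OCOC)c(Br)c1Br)c1cc(OCOC)c(OC)c(Br)c1
F8 | step 13 | 2,3-dibromo-1-iodo-4,5-bis(methoxymethoxy)benzene | COCOc1cc(I)c(Br)c(Br)c1OCOC
F9 | step 13 | [2,3-dibromo-4,5-bis(methoxymethoxy)phenyl]magnesium chloride | COCOc1cc([Mg]Cl)c(Br)c(Br)c1OCOC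
F10 | step 5 | 1-bromo-2-methoxy-3-(methoxymethoxy)-5-[2-(methylsulfanyl)-2-(methylsulfinyl)ethenyl]benzene | COCOc1cc(C=C(SC)S(C)=O)cc(Br)c1OC
F11 | step 5 | methyl (3-bromo-5-hydroxy-4-methoxyphenyl)acetate | COC(=O)Cc1cc(O)c(OC)c(Br)c1
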